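**Retrosynthetic overview**
1. With guaiane numbering (five-membered ring C1–C5; seven-membered ring C1, C5–C10), the target goes back to cycloadduct 16 by phenol desilylation, syn-dehydration to C3=C4, vanilloylation at O8, methyl addition at C4, ketal hydrolysis and hydroxyl-directed hydrogenation that sets C7.
2. The strategy rests on the seven-membered ring C1/C5–C10: it carries C1=C10 at the ring fusion and, 1,4 to it, the C6–C7 bond next to oxygenated C8. This is the cyclohepta-1,4-diene formed when an alkyne (C1, C10) joins a vinylcyclopropane (C5–C9), so 16 is cut at C1–C5 and C9–C10 to give enyne 15.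
3. 15 is cut at C5=C6 (E-selective olefination) into cyclopropane aldehyde 6 and ketal sulfone 14.
4. 6 comes from (E)-silyloxy allylic alcohol 4 by hydroxyl-directed asymmetric cyclopropanation (sets C7 and C8, adds C9); 14 comes from a pentynyl Grignard reagent and chloroacetamide 8.
5. Ring order: cyclopropane (step 4), then the five- and seven-membered rings together in step 11 (the five-membered ring closes first within the catalytic cycle).

Key step: step 11

**Remarks on the chemistry (assumptions)**
- Locants are guaiane locants: C14 is the methyl on C10, C15 the methyl on C4, the isopropyl group sits on C7; "15-nor" means C4 carries no methyl.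
- The facial sense of the directed cyclopropanation is assumed to follow (E)-cinnamyl alcohol, for which the (4R,5R)-dioxaborolane gives the (1S,2S)-cyclopropylmethanol.
- The cyclopropane is made before the diene is assembled because a zinc carbenoid has no dependable enantiocontrol on a silyl dienol ether without a directing hydroxyl. The silyl group is triisopropylsilyl to add bulk at C8.
- Some descriptors change between intermediates only because substituent priorities change (cyclopropane C1: 1S in 5, 1R in 6; C5: 5S in 16–24, 5R in 25 and 26). No centre is inverted.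

**Route**

Step 1
Reactants: 1 ethyl 3-methylbutanoate
Product: 2 ethyl 2-formyl-3-methylbutanoate (racemic; largely the enol)
Conditions: LiN(iPr)2, THF, −78 °C; HCO2Et, −78 → 0 °C; 1 M HCl
Reagents that add atoms: ethyl formate, CCOC=O
Why: Crossed Claisen condensation (C-formylation) of the lithium ester enolate with the non-enolisable formate, driven by deprotonation of the β-formyl ester as it forms; its stereocentre disappears in step 2.

Step 2
Reactants: 2 ethyl 2-formyl-3-methylbutanoate
Product: 3 ethyl (E)-2-(propan-2-yl)-3-[(triisopropylsilyl)oxy]prop-2-enoate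
Conditions: iPr3SiOTf, Et3N, CH2Cl2, 0 °C
Reagents that add atoms: triisopropylsilyl trifluoromethanesulfonate, CC(C)[Si](OS(=O)(=O)C(F)(F)F)(C(C)C)C(C)C
Why: Silyl enol ether formation on the formyl oxygen under non-chelating amine conditions should give the dipole-minimised E isomer (OSi trans to the ester, cis to isopropyl), the geometry that later becomes the trans relationship of O8 and C6 on the cyclopropane.

Step 3
Reactants: 3 ethyl (E)-2-(propan-2-yl)-3-[(triisopropylsilyl)oxy]prop-2-enoate
Product: 4 (E)-2-(propan-2-yl)-3-[(triisopropylsilyl)oxy]prop-2-en-1-ol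
Conditions: iBu2AlH (2.5 equiv), CH2Cl2, −78 °C; aq. KNaC4H4O6
Reagents that add atoms: none
Why: 1,2-Reduction of the ester by iBu2AlH at low temperature gives the allylic alcohol, leaves the bulky silyl enol ether intact and keeps the E geometry, which also rules out O-to-O silyl transfer.

Step 4
Reactants: 4 (E)-2-(propan-2-yl)-3-[(triisopropylsilyl)oxy]prop-2-en-1-ol
Product: 5 [(1S,2S)-1-(propan-2-yl)-2-[(triisopropylsilyl)oxy]cyclopropyl]methanol
Conditions: Zn(CH2I)2·DME (from Et2Zn, CH2I2, DME), (4R,5R)-2-butyl-N,N,N',N'-tetramethyl-1,3,2-dioxaborolane-4,5-dicarboxamide (1.2 equiv), CH2Cl2, −10 °C → rt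
Reagents that add atoms: diiodomethane, ICI
Why: Charette asymmetric cyclopropanation (hydroxyl-directed Simmons–Smith reaction): the zinc alkoxide bound to the chiral dioxaborolane delivers CH2 (C9) to one face of the electron-rich enol ether and sets C7 and C8 as (1S,2S), while stereospecific syn addition to the E alkene places the silyloxy group trans to CH2OH.

Step 5
Reactants: 5 [(1S,2S)-1-(propan-2-yl)-2-[(triisopropylsilyl)oxy]cyclopropyl]methanol
Product: 6 (1R,2S)-1-(propan-2-yl)-2-[(triisopropylsilyl)oxy]cyclopropane-1-carbaldehyde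
Conditions: Dess–Martin periodinane, NaHCO3, CH2Cl2, 0 °C → rt
Reagents that add atoms: none
Why: Dess–Martin oxidation under buffered, neutral conditions gives the aldehyde of the donor–acceptor cyclopropane without acid or fluoride, and the quaternary α-carbon cannot epimerise.

Step 6
Reactants: 7 5-bromopent-2-yne; 8 2-chloro-N-methoxy-N-methylacetamide
Product: 10 1-chlorohept-5-yn-2-one, via pent-3-yn-1-ylmagnesium bromide 9 (not isolated)
Conditions: Mg, THF, 35 °C; then 8, −78 → 0 °C; aq. NH4Cl
Reagents that add atoms: none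
Why: Weinreb ketone synthesis: the Grignard reagent adds once to the N-methoxy-N-methylamide through the stable magnesium chelate, and the α-chloride is not displaced at low temperature.

Step 7
Reactants: 10 1-chlorohept-5-yn-2-one; 11 1-phenyl-1H-tetrazole-5-thiol
Product: 12 1-[(1-phenyl-1H-tetrazol-5-yl)sulfanyl]hept-5-yn-2-one
Conditions: Et3N, CH2Cl2, 0 °C → rt
Reagents that add atoms: none
Why: SN2 S-alkylation of the thiolate by the activated α-chloroketone.

Step 8
Reactants: 12 1-[(1-phenyl-1H-tetrazol-5-yl)sulfanyl]hept-5-yn-2-one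
Product: 13 5-({[2-(pent-3-yn-1-yl)-1,3-dioxolan-2-yl]methyl}sulfanyl)-1-phenyl-1H-tetrazole
Conditions: HOCH2CH2OH, TsOH·H2O (cat.), toluene, reflux (Dean–Stark)
Reagents that add atoms: ethane-1,2-diol, OCCO
Why: Acid-catalysed ketalisation with azeotropic removal of water installs the C4 dioxolane before the neighbouring position is turned into a sulfone; alkyne and tetrazolyl sulfide are inert.

Step 9
Reactants: 13 5-({[2-(pent-3-yn-1-yl)-1,3-dioxolan-2-yl]methyl}sulfanyl)-1-phenyl-1H-tetrazole
Product: 14 5-({[2-(pent-3-yn-1-yl)-1,3-dioxolan-2-yl]methyl}sulfonyl)-1-phenyl-1H-tetrazole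
Conditions: (NH4)6Mo7O24·4H2O (cat.), 30% H2O2, EtOH, 0 °C → rt
Reagents that add atoms: hydrogen peroxide, OO
Why: Molybdate-catalysed oxidation of sulfide to sulfone, to which the internal alkyne and the dioxolane (deactivated toward hydrolysis by the adjacent sulfonyl group) are inert.

Step 10
Reactants: 6 (1R,2S)-1-(propan-2-yl)-2-[(triisopropylsilyl)oxy]cyclopropane-1-carbaldehyde; 14 5-({[2-(pent-3-yn-1-yl)-1,3-dioxolan-2-yl]methyl}sulfonyl)-1-phenyl-1H-tetrazole
Product: 15 {[(1S,2S)-2-{(E)-2-[2-(pent-3-yn-1-yl)-1,3-dioxolan-2-yl]ethenyl}-2-(propan-2-yl)cyclopropyl]oxy}tri(propan-2-yl)silane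
Conditions: KN(SiMe3)2, THF, −78 °C → rt (base added to 6 + 14)
Reagents that add atoms: none
Why: Julia–Kocienski olefination: the sulfonyl carbanion adds to the non-enolisable aldehyde, and Smiles rearrangement with loss of SO2 and tetrazolate gives C5=C6, E being expected for a phenyltetrazolyl sulfone, an α-quaternary aldehyde and an alkene flanked by two quaternary carbons; no stereocentre is touched.

Step 11
Reactants: 15 {[(1S,2S)-2-{(E)-2-[2-(pent-3-yn-1-yl)-1,3-dioxolan-2-yl]ethenyl}-2-(propan-2-yl)cyclopropyl]oxy}tri(propan-2-yl)silane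
Product: 16 (5S,8S)-4,4-(ethylenedioxy)-8-[(triisopropylsilyl)oxy]-15-norguaia-1(10),6-diene
Conditions: [Rh(CO)2Cl]2 (5 mol%), ClCH2CH2Cl, 50–80 °C
Reagents that add atoms: none
Why: Monovalent rhodium binds the alkene and alkyne of 15, cleaves the cyclopropane bond C7–C9 by oxidative addition to a σ(C9),π-allyl(C5–C7) rhodacycle, inserts the tethered alkyne at the C5 terminus (C1–C5) and finishes by C9–C10 reductive elimination; the closest known reaction type is the rhodium-catalysed intramolecular [5+2] cycloaddition of alkyne-tethered vinylcyclopropanes, including 1,2-disubstituted cyclopropanes, of which a 2-silyloxy member has not been tested. The five-membered ring (C1–C5) closes by 5-exo migratory insertion across the three-atom tether, and the seven-membered ring (C1, C5–C10) closes by reductive elimination from the eight-membered rhodacycle. C5 is the only new stereocentre and is set by C8: the process is suprafacial on the five-carbon unit, the E alkene puts H5 inside the s-cis vinylcyclopropane, and a silyloxy group trans to the vinyl group therefore ends with H5 and H8 cis, i.e. (5S,8S). The step needs cleavage of C7–C9 and not of the oxygen-substituted C7–C8 bond; sterics should secure this, because insertion into C7–C8 would put rhodium on a secondary carbon bearing OSi(iPr)3 whereas C9 is an unhindered methylene, and the neutral carbonyl chloride catalyst is not Lewis acidic enough to ionise the donor cyclopropane or the ketal. The isopropyl group on C7 raises the population of the reactive s-cis conformer and the quaternary C4 favours ring closure.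

Step 12
Reactants: 16 (5S,8S)-4,4-(ethylenedioxy)-8-[(triisopropylsilyl)oxy]-15-norguaia-1(10),6-diene
Product: 17 (5S,8S)-4,4-(ethylenedioxy)-15-norguaia-1(10),6-dien-8-ol
Conditions: Bu4NF, THF, rt
Reagents that add atoms: none
Why: Fluoride-induced Si–O cleavage frees the allylic C8 hydroxyl; ketal and both alkenes are inert to fluoride.

Step 13
Reactants: 17 (5S,8S)-4,4-(ethylenedioxy)-15-norguaia-1(10),6-dien-8-ol
Product: 18 (5S,7R,8S)-4,4-(ethylenedioxy)-15-norguai-1(10)-en-8-ol
Conditions: H2 (1 atm), [Ir(cod)(PCy3)(py)]PF6 (5 mol%), CH2Cl2, 0 °C → rt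
Reagents that add atoms: none
Why: Hydroxyl-directed hydrogenation with the cationic iridium catalyst: the C8 hydroxyl binds the metal and hydrogen adds to the adjacent trisubstituted C6=C7 on the hydroxyl face, so H7 ends cis to OH and isopropyl trans (7R), while the tetrasubstituted C1=C10 reacts much more slowly.

Step 14
Reactants: 18 (5S,7R,8S)-4,4-(ethylenedioxy)-15-norguai-1(10)-en-8-ol
Product: 19 (5S,7R,8S)-8-hydroxy-15-norguai-1(10)-en-4-one
Conditions: pyridinium p-toluenesulfonate (cat.), acetone–H2O, rt → 40 °C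
Reagents that add atoms: water, O
Why: Acid-catalysed ketal hydrolysis under weakly acidic conditions, chosen so that the tetrasubstituted β,γ-alkene stays out of conjugation and C5 is not enolised.

Step 15
Reactants: 19 (5S,7R,8S)-8-hydroxy-15-norguai-1(10)-en-4-one
Product: 20 (4R,5S,7R,8S)-guai-1(10)-ene-4,8-diol
Conditions: MeCeCl2 (from MeLi and CeCl3; 3 equiv), THF, −78 °C
Reagents that add atoms: methylcerium dichloride, C[Ce](Cl)Cl (from methyllithium, C[Li])
Why: 1,2-Addition of the weakly basic organocerium reagent (no enolisation of the β,γ-unsaturated ketone; one equivalent is consumed by the hydroxyl) from the cyclopentanone face anti to C6 on C5, which should place the methyl cis to H5 and the tertiary hydroxyl trans to H5 (4R).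

Step 16
Reactants: 21 vanillic acid (4-hydroxy-3-methoxybenzoic acid)
Product: 23 4-[(tert-butyldimethylsilyl)oxy]-3-methoxybenzoic acid, via bis-silylated vanillic acid 22 (not isolated)
Conditions: tBuMe2SiCl, imidazole, DMF, rt; then AcOH–THF–H2O, rt
Reagents that add atoms: tert-butyldimethylsilyl chloride, CC(C)(C)[Si](C)(C)Cl
Why: Silylation of phenol and acid followed by selective hydrolysis of the labile silyl ester leaves the aryl silyl ether as phenol protection.

Step 17
Reactants: 20 (4R,5S,7R,8S)-guai-1(10)-ene-4,8-diol; 23 4-[(tert-butyldimethylsilyl)oxy]-3-methoxybenzoic acid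
Product: 24 (4R,5S,7R,8S)-4-hydroxyguai-1(10)-en-8-yl 4-[(tert-butyldimethylsilyl)oxy]-3-methoxybenzoate
Conditions: N,N'-dicyclohexylcarbodiimide, 4-(dimethylamino)pyridine, CH2Cl2, rt
Reagents that add atoms: none
Why: Steglich esterification acylates the secondary C8 hydroxyl, and the tertiary C4 hydroxyl does not react under these conditions.

Step 18
Reactants: 24 (4R,5S,7R,8S)-4-hydroxyguai-1(10)-en-8-yl 4-[(tert-butyldimethylsilyl)oxy]-3-methoxybenzoate
Product: 25 (5R,7R,8S)-guaia-1(10),3-dien-8-yl 4-[(tert-butyldimethylsilyl)oxy]-3-methoxybenzoate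
Conditions: Burgess reagent (MeO2CN−SO2N+Et3), toluene, 60 °C
Reagents that add atoms: none
Why: Burgess dehydration is a syn elimination through the sulfamate ester; with the hydroxyl trans to H5 only one C3 hydrogen and the methyl hydrogens are syn, and the more substituted endocyclic C3=C4 alkene is expected under neutral conditions that leave the skipped diene and the ester alone.

Step 19
Reactants: 25 (5R,7R,8S)-guaia-1(10),3-dien-8-yl 4-[(tert-butyldimethylsilyl)oxy]-3-methoxybenzoate
Product: 26 (5R,7R,8S)-guaia-1(10),3-dien-8-yl 4-hydroxy-3-methoxybenzoate (target)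
Conditions: Bu4NF, AcOH, THF, 0 °C
Reagents that add atoms: none
Why: Fluoride cleavage of the aryl silyl ether, buffered with acetic acid so that no free phenoxide or alkoxide is present, leaves the ester and the skipped diene untouched.

**Compound list**
1 | ethyl 3-methylbutanoate | CCOC(=O)CC(C)C | starting material
2 | ethyl 2-formyl-3-methylbutanoate (racemic, largely enol) | CCOC(=O)C(C=O)C(C)C | intermediate
3 | ethyl (E)-2-(propan-2-yl)-3-[(triisopropylsilyl)oxy]prop-2-enoate | CCOC(=O)/C(C(C)C)=C/O[Si](C(C)C)(C(C)C)C(C)C | intermediate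
4 | (E)-2-(propan-2-yl)-3-[(triisopropylsilyl)oxy]prop-2-en-1-ol | OC/C(C(C)C)=C/O[Si](C(C)C)(C(C)C)C(C)C | intermediate
5 | [(1S,2S)-1-(propan-2-yl)-2-[(triisopropylsilyl)oxy]cyclopropyl]methanol | OC[C@@]1(C(C)C)C[C@@H]1O[Si](C(C)C)(C(C)C)C(C)C | intermediate
6 | (1R,2S)-1-(propan-2-yl)-2-[(triisopropylsilyl)oxy]cyclopropane-1-carbaldehyde | O=C[C@@]1(C(C)C)C[C@@H]1O[Si](C(C)C)(C(C)C)C(C)C | intermediate
7 | 5-bromopent-2-yne | CC#CCCBr | starting material
8 | 2-chloro-N-methoxy-N-methylacetamide | CON(C)C(=O)CCl | starting material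
9 | pent-3-yn-1-ylmagnesium bromide | CC#CCC[Mg]Br | intermediate
10 | 1-chlorohept-5-yn-2-one | CC#CCCC(=O)CCl | intermediate
11 | 1-phenyl-1H-tetrazole-5-thiol | Sc1nnnn1-c1ccccc1 | starting material
12 | 1-[(1-phenyl-1H-tetrazol-5-yl)sulfanyl]hept-5-yn-2-one | CC#CCCC(=O)CSc1nnnn1-c1ccccc1 | intermediate
13 | 5-({[2-(pent-3-yn-1-yl)-1,3-dioxolan-2-yl]methyl}sulfanyl)-1-phenyl-1H-tetrazole | CC#CCCC1(CSc2nnnn2-c2ccccc2)OCCO1 | intermediate
14 | 5-({[2-(pent-3-yn-1-yl)-1,3-dioxolan-2-yl]methyl}sulfonyl)-1-phenyl-1H-tetrazole | CC#CCCC1(CS(=O)(=O)c2nnnn2-c2ccccc2)OCCO1 | intermediate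
15 | {[(1S,2S)-2-{(E)-2-[2-(pent-3-yn-1-yl)-1,3-dioxolan-2-yl]ethenyl}-2-(propan-2-yl)cyclopropyl]oxy}tri(propan-2-yl)silane (alkyne-tethered E-vinylcyclopropane; silyloxy trans to vinyl) | CC#CCCC1(OCCO1)/C=C/[C@@]2(C(C)C)C[C@@H]2O[Si](C(C)C)(C(C)C)C(C)C | intermediate
16 | (5S,8S)-4,4-(ethylenedioxy)-8-[(triisopropylsilyl)oxy]-15-norguaia-1(10),6-diene (hydroazulene; H5 and H8 cis) | CC1=C2CCC3(OCCO3)[C@H]2C=C(C(C)C)[C@@H](O[Si](C(C)C)(C(C)C)C(C)C)C1 | intermediate
17 | (5S,8S)-4,4-(ethylenedioxy)-15-norguaia-1(10),6-dien-8-ol | CC1=C2CCC3(OCCO3)[C@H]2C=C(C(C)C)[C@@H](O)C1 | intermediate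
18 | (5S,7R,8S)-4,4-(ethylenedioxy)-15-norguai-1(10)-en-8-ol (H7 cis to OH) | O[C@H]1CC(C)=C2CCC3(OCCO3)[C@H]2C[C@@H]1C(C)C | intermediate
19 | (5S,7R,8S)-8-hydroxy-15-norguai-1(10)-en-4-one | O[C@H]1CC(C)=C2CCC(=O)[C@H]2C[C@@H]1C(C)C | intermediate
20 | (4R,5S,7R,8S)-guai-1(10)-ene-4,8-diol (C4 methyl cis to H5) | O[C@H]1CC(C)=C2CC[C@@](C)(O)[C@H]2C[C@@H]1C(C)C | intermediate
21 | vanillic acid (4-hydroxy-3-methoxybenzoic acid) | COc1cc(C(=O)O)ccc1O | starting material
22 | tert-butyldimethylsilyl 4-[(tert-butyldimethylsilyl)oxy]-3-methoxybenzoate | COc1cc(C(=O)O[Si](C)(C)C(C)(C)C)ccc1O[Si](C)(C)C(C)(C)C | intermediate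
23 | 4-[(tert-butyldimethylsilyl)oxy]-3-methoxybenzoic acid | COc1cc(C(=O)O)ccc1O[Si](C)(C)C(C)(C)C | intermediate
24 | (4R,5S,7R,8S)-4-hydroxyguai-1(10)-en-8-yl 4-[(tert-butyldimethylsilyl)oxy]-3-methoxybenzoate | COc1cc(C(=O)O[C@H]2CC(C)=C3CC[C@@](C)(O)[C@H]3C[C@@H]2C(C)C)ccc1O[Si](C)(C)C(C)(C)C | intermediate
25 | (5R,7R,8S)-guaia-1(10),3-dien-8-yl 4-[(tert-butyldimethylsilyl)oxy]-3-methoxybenzoate | COc1cc(C(=O)O[C@H]2CC(C)=C3CC=C(C)[C@H]3C[C@@H]2C(C)C)ccc1O[Si](C)(C)C(C)(C)C | intermediate
26 | (5R,7R,8S)-guaia-1(10),3-dien-8-yl 4-hydroxy-3-methoxybenzoate [(6S,7R,8aR)-1,4-dimethyl-7-(propan-2-yl)-3,5,6,7,8,8a-hexahydroazulen-6-yl vanillate] | COc1cc(C(=O)O[C@H]2CC(C)=C3CC=C(C)[C@H]3C[C@@H]2C(C)C)ccc1O | target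

**Step count**
Total: 19 steps. Longest linear sequence: 14 steps (1–5, 10–15, 17–19).

**Steps most likely to fail**

1. Step 11. Rhodium may insert into the oxygen-substituted C7–C8 bond, which the silyloxy donor weakens, instead of C7–C9, or may open the donor cyclopropane without cycloaddition. The fallback sets out from 15 and returns at 17. The silyl ether is exchanged for an acyloxy group before the cycloaddition, which takes away the donor activation of C7–C8 and keeps a bulky group at C8. 15 is desilylated with Bu4NF/AcOH in THF at 0 °C to the cyclopropanol F1. This is acylated at once (pivaloyl chloride, pyridine, 4-(dimethylamino)pyridine, CH2Cl2, 0 °C) to the cyclopropyl pivalate F2. The same [Rh(CO)2Cl]2-catalysed [5+2] cycloaddition should then give the hydroazulene pivalate F3, and iBu2AlH (CH2Cl2, −78 °C) cleaves the ester to allylic alcohol 17.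

2. Step 18. The syn elimination may go toward the exocyclic methylene, or partial ionisation at C4 may remove H5 and give the conjugated C4=C5/C1=C10 diene; a wrong C4 configuration from step 15 would act the same way. The fallback sets out from 19 and returns at 25. The C4 methyl and C3=C4 are made by enol triflate cross-coupling instead of addition and dehydration. 19 is esterified with 23 (N,N'-dicyclohexylcarbodiimide, 4-(dimethylamino)pyridine) to the keto ester F4. LiN(SiMe3)2 in THF at −78 °C deprotonates the less hindered C3 methylene and PhNTf2 traps the enolate as the enol triflate F5. Negishi coupling with MeZnCl and Pd(PPh3)4 (zerovalent palladium) in THF gives 25.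

3. Step 14. The liberated β,γ-unsaturated ketone may enolise toward C5 under acid, with epimerisation at C5 or migration of C1=C10 into conjugation. The fallback sets out from 18 and returns at 25. The ketone is never set free, and steps 15, 17 and 18 are replaced by a Shapiro sequence. 18 is treated with 2,4,6-triisopropylbenzenesulfonyl hydrazide and catalytic pyridinium p-toluenesulfonate (THF, rt), which exchanges the ketal carbon directly into the (E)-hydrazone F6. Excess n-BuLi (THF, −78 → 0 °C) removes N–H, O–H and the syn C3–H; loss of sulfinate and N2 gives the C4 vinyllithium, and MeI gives the dienol F7. Steglich esterification of F7 with 23 gives 25.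

**Further compounds**
F1 | step 11 | (1S,2S)-2-{(E)-2-[2-(pent-3-yn-1-yl)-1,3-dioxolan-2-yl]ethenyl}-2-(propan-2-yl)cyclopropan-1-ol | CC#CCCC1(OCCO1)/C=C/[C@@]2(C(C)C)C[C@@H]2O
F2 | step 11 | (1S,2S)-2-{(E)-2-[2-(pent-3-yn-1-yl)-1,3-dioxolan-2-yl]ethenyl}-2-(propan-2-yl)cyclopropyl 2,2-dimethylpropanoate | CC#CCCC1(OCCO1)/C=C/[C@@]2(C(C)C)C[C@@H]2OC(=O)C(C)(C)C
F3 | step 11 | (5S,8S)-4,4-(ethylenedioxy)-15-norguaia-1(10),6-dien-8-yl 2,2-dimethylpropanoate | CC1=C2CCC3(OCCO3)[C@H]2C=C(C(C)C)[C@@H](OC(=O)C(C)(C)C)C1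
F4 | step 18 | (5S,7R,8S)-4-oxo-15-norguai-1(10)-en-8-yl 4-[(tert-butyldimethylsilyl)oxy]-3-methoxybenzoate | COc1cc(C(=O)O[C@H]2CC(C)=C3CCC(=O)[C@H]3C[C@@H]2C(C)C)ccc1O[Si](C)(C)C(C)(C)C
F5 | step 18 | (5S,7R,8S)-4-{[(trifluoromethyl)sulfonyl]oxy}-15-norguaia-1(10),3-dien-8-yl 4-[(tert-butyldimethylsilyl)oxy]-3-methoxybenzoate | COc1cc(C(=O)O[C@H]2CC(C)=C3CC=C(OS(=O)(=O)C(F)(F)F)[C@H]3C[C@@H]2C(C)C)ccc1O[Si](C)(C)C(C)(C)C
F6 | step 14 | N'-[(4E,5S,7R,8S)-8-hydroxy-15-norguai-1(10)-en-4-ylidene]-2,4,6-tri(propan-2-yl)benzenesulfonohydrazide | O[C@H]1CC(C)=C2CC/C(=N\NS(=O)(=O)c3c(C(C)C)cc(C(C)C)cc3C(C)C)[C@H]2C[C@@H]1C(C)C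
F7 | step 14 | (5R,7R,8S)-guaia-1(10),3-dien-8-ol | O[C@H]1CC(C)=C2CC=C(C)[C@H]2C[C@@H]1C(C)C
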